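**Assumption:** (+)-Taxifolin [(2R,3R)-dihydroquercetin, larch extract] is taken as a cheap commercial chiral starting material. The target SMILES decodes to the same (2R,3R)-trans configuration, with geranyl at C6, 4'-OMe and 3'-OH. The boron chelate is written as its own step, although it is generated and irradiated in the same solution.

## Retrosynthetic overview

1. C6–C1'' (aryl–geranyl): formed last by a light-driven 1,3 O→C shift of the geranyl group from O7, run on the O5,O4-diphenylboron chelate 7 of aryl geranyl ether 5, then boron removal to give 8.
2. O4'–CH3: methylation of the catechol of 3, with O7 already capped by the geranyl group.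
3. O7–C1'': Williamson etherification of (+)-taxifolin 1 with geranyl bromide 2.
4. No ring is built. Rings A, B and C and both stereocentres come intact from 1; the geranyl ether is first the O7 protecting group and then the source of the C6 substituent.

## Route

**Step 1**
Reactants: 1, (+)-taxifolin [(2R,3R)-2-(3,4-dihydroxyphenyl)-3,5,7-trihydroxychroman-4-one]; 2, geranyl bromide [(E)-1-bromo-3,7-dimethylocta-2,6-diene]
Product: 3, 7-O-geranyltaxifolin [(2R,3R)-2-(3,4-dihydroxyphenyl)-7-{[(E)-3,7-dimethylocta-2,6-dienyl]oxy}-3,5-dihydroxychroman-4-one]
Conditions: 2 (1.0 equiv), K2CO3 (1.0 equiv), DMF, 0 °C → rt, Ar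
Reagents that add atoms: geranyl bromide, CC(C)=CCC/C(C)=C/CBr
Why: Williamson etherification; 7-OH (para to the C4 carbonyl, pKa ≈ 7.5) is the most acidic hydroxyl, so limited base ionises it first and the phenoxide displaces bromide at the primary allylic carbon with the (E)-alkene unchanged, while the hydrogen-bonded 5-OH, the catechol and the secondary 3-OH stay protonated; C2 and C3 are untouched.

**Step 2**
Reactants: 3, 7-O-geranyltaxifolin; 4, iodomethane
Product: 5, 7-O-geranyl-4'-O-methyltaxifolin [(2R,3R)-7-{[(E)-3,7-dimethylocta-2,6-dienyl]oxy}-3,5-dihydroxy-2-(3-hydroxy-4-methoxyphenyl)chroman-4-one]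
Conditions: MeI (1.1 equiv), K2CO3 (1.0 equiv), DMF, 0 °C → rt, Ar; chromatographic removal of the 3'-O-methyl isomer
Reagents that add atoms: iodomethane, CI
Why: Williamson methylation of the catechol monoanion; with O7 blocked, the catechol is the most acidic remaining site, and 4'-O (para to the O-bearing benzylic C2, whose phenoxide gains some stabilisation from σ*C2–O1) is expected to be alkylated preferentially, though only modestly (about 2:1 over 3'-O, isomers separable; regiochemistry confirmed by NOE from OMe to H-5'); 5-OH and 3-OH do not react and the stereocentres are unchanged (J2,3 ≈ 11–12 Hz as a check).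

**Step 3**
Reactants: 5, 7-O-geranyl-4'-O-methyltaxifolin; 6, diphenylborinic anhydride (Ph2B–O–BPh2)
Product: 7, O5,O4-diphenylboron chelate of 5 [six-membered C4=O→B(Ph)2–O5 ring on the A/C rings; 7-O-geranyl, 3-OH, 3'-OH and 4'-OMe unchanged; (2R,3R,E)]
Conditions: 6 (0.55 equiv), 4 Å MS, degassed MeCN (5 mM in 5), rt, 30 min, Ar; solution used directly in Step 4
Reagents that add atoms: diphenylborinic anhydride, c1ccccc1B(c1ccccc1)OB(c1ccccc1)c1ccccc1
Why: Borinic anhydride condensation with the 5-OH/C4=O pair gives the tetracoordinate six-membered O,O-chelate (the same chelation that makes 5-hydroxy-4-keto flavonoids fluoresce with diphenylborinate stains), with water taken up by the sieves; this phenolate chelate is favoured over a five-membered 3-alkoxide chelate or a labile monodentate 3'-O-borinate, and C2/C3 are not involved (check: loss of the 5-OH signal near δ 11.9, tetracoordinate 11B signal).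

**Step 4**
Reactants: 7, O5,O4-diphenylboron chelate of 5
Product: 8, 4'-O-methyldiplacol (target) [(2R,3R)-6-[(E)-3,7-dimethylocta-2,6-dienyl]-3,5,7-trihydroxy-2-(3-hydroxy-4-methoxyphenyl)chroman-4-one]
Conditions: hν 370 nm LED, FEP flow coil, degassed MeCN, 15 °C, to about 80% conversion; then HOCH2CH2NH2 (1.5 equiv), MeOH, rt, 10 min; pH 5 buffer work-up
Reagents that add atoms: none (boron is removed as 2-aminoethyl diphenylborinate; only H is returned to O5)
Why: Proposed new method: boron-chelate-gated photo-Claisen (radical-pair 1,3 O→C geranyl shift). The closest known reactions are the 254 nm photo-Claisen rearrangement of allyl aryl ethers and the photo-Fries rearrangement, which have not been shown on 5-hydroxy-4-chromanones because the O5–H···O=C4 unit deactivates the excited state by proton transfer. Replacing that proton by BPh2 closes this decay channel and should shift absorption to about 370–385 nm, where only the chelated A ring absorbs. Its O7→chelate charge-transfer S1 state (about 75 kcal/mol) lies well above the ArO–geranyl bond strength (about 50 kcal/mol), so O7–C1'' homolysis should give a caged aryloxyl/geranyl radical pair that recombines at C6 through the unhindered C1'' terminus and tautomerises to the 7-phenol. C6 is expected to be preferred over C8 because chelation fixes C4a=C5/C6=C7 double-bond character: only C6 attack keeps the O4=C4–C4a=C5–O5 chelate conjugated (thermal Claisen of chelated 2-hydroxy-4-allyloxyaryl ketones shows the same bias to the carbon between the two oxygens). The (E)-alkene is retained because the allyl radical keeps its configuration on the cage timescale; C2 and C3 are remote and no new stereocentre forms; ethanolamine then strips boron as its stable N→B borinate.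

## Compound list

1 | (+)-taxifolin, (2R,3R) | Oc1ccc([C@H]2Oc3cc(O)cc(O)c3C(=O)[C@@H]2O)cc1O | starting material
2 | geranyl bromide, (E) | CC(C)=CCC/C(C)=C/CBr | starting material
3 | 7-O-geranyltaxifolin, (2R,3R,E) | Oc1ccc([C@H]2Oc3cc(OC/C=C(\C)CCC=C(C)C)cc(O)c3C(=O)[C@@H]2O)cc1O | intermediate
4 | iodomethane | CI | starting material
5 | 7-O-geranyl-4'-O-methyltaxifolin, (2R,3R,E) | COc1ccc([C@H]2Oc3cc(OC/C=C(\C)CCC=C(C)C)cc(O)c3C(=O)[C@@H]2O)cc1O | intermediate
6 | diphenylborinic anhydride | c1ccccc1B(c1ccccc1)OB(c1ccccc1)c1ccccc1 | starting material
7 | O5,O4-diphenylboron chelate of 5, (2R,3R,E) | COc1ccc([C@H]2Oc3cc(OC/C=C(\C)CCC=C(C)C)cc4c3C(=[O+][B-](c5ccccc5)(c6ccccc6)O4)[C@@H]2O)cc1O | intermediate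
8 | 4'-O-methyldiplacol, (2R,3R)-6-geranyl-3,5,7-trihydroxy-2-(3-hydroxy-4-methoxyphenyl)chroman-4-one | COc1ccc([C@H]2Oc3cc(O)c(C/C=C(\C)CCC=C(C)C)c(O)c3C(=O)[C@@H]2O)cc1O | target

## Summary

Total steps: 4 (Steps 3 and 4 are telescoped in one solution, so three isolations). Longest linear sequence: 4.

**Steps most likely to fail**

1. **Step 4 (proposed new step).** Risks are slow O–C homolysis from the low-energy chelate state, C8 recombination (a C6:C8 ratio of about 3:1 is the realistic hope), recombination at the tertiary C3'' terminus, cage escape to 4'-O-methyltaxifolin, and secondary photocyclisation of the product's 7-OH onto the 2'',3''-alkene. Incomplete or mis-sited chelation in Step 3 would show up here as unreactive 5. Fallback (known chemistry): drop the chelate and the light and carry out the acid-clay (montmorillonite K10, CH2Cl2, 0 °C) ionic [1,3] O→C shift of the geranyl ether directly on 5, which is known for prenyl and geranyl ethers of 2-hydroxyaryl ketones, then separate the 6- from the 8-isomer.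

2. **Step 2.** The 4'-OH/3'-OH acidity difference is small, so the ratio may be lower than hoped; base may also cause some C2 epimerisation through the 4'-phenoxide/quinone methide (the cis isomer is separable, and C3 fixes the absolute configuration). Fallback: switch the chiral-pool source to (2S)-hesperetin (from hesperidin; enantiopurity at C2 must be checked), which already carries 4'-OMe/3'-OH. Protect the phenols, install 3-OH trans to the C2 aryl by silyl enol ether/DMDO (Rubottom) oxidation under control of C2, deprotect, then O7-geranylate to rejoin at 5.

3. **Step 1.** Risks are competing catechol O-alkylation or bis-alkylation, and air oxidation of the catechol under base. Fallback: base-free, acidity-selective Mitsunobu etherification of the 7-OH with geraniol (PPh3, DIAD, THF, 0 °C) in place of phenoxide alkylation.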